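## Structural features

25 is an achiral 2-arylbenzofuran. Ring A is the benzo ring of the benzofuran, the furan carries the formyl group on C3, and C2 is bonded to C1′ of a resorcinol-type ring B. Ring A has OH on C6 and a prenyl group on C7, the position between O6 and the furan oxygen; ring B has OH on C2′ and C4′ and a prenyl group on C5′. The target has no stereocentre; the only stereocentres in the route are the adjacent C2 and C3 of dihydrobenzofuran 22, which are set together and later erased. The fragile parts are the two prenyl alkenes, each ortho to a phenol (acid closes them to chromans, electrophiles and oxidants attack them), the electron-rich phenols, and the aldehyde, which lies within reach of the 2′-hydroxyl (cyclic acetal formation). The real difficulty is the fully substituted C2=C3 bond: C2 needs ring B and C3 needs one carbon. The isomer with the two carbonyl carbons exchanged (a 3-aroylbenzofuran) becomes accessible whenever a free ring A phenol meets an unmasked formyl carbon. A second difficulty is placing one prenyl group at a defined position on each of two different oxygenated rings. The key step uses the O1–C2=C3 enol ether: C2 is the acidic carbon that can carry boron and C3 is the nucleophilic β-carbon, so ring B moves from boron to C2 as C3 bonds to a formyl cation equivalent.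

## Logic of the disconnections

25 from 24. The three O–CH2OMe bonds and the two C–OMe bonds of the C3 acetal are cut. Phenols and a free aldehyde cannot pass through organolithium chemistry or meet a carbenium ion, so all are masked by acetals that leave in one acidic operation. The forward step needs acid mild enough to spare the prenyl/phenol pairs and enough water for the C3 carbon to end as CHO and not as a cyclic acetal with O2′.

24 from 23 from 22. The C2=C3 π-bond is traced back to C2–OH and C3–H (dehydration), and C2–O to C2–B (oxidation). Boron on C2 is the residue of the key step, and 22 already holds every carbon of the target. The forward steps need an oxidant that leaves the alkenes alone. They must also keep the O1–C2 bond closed until the furan is aromatic, because a free ring A phenol next to an opened acetal would lead to the 3-aroyl isomer.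

22 from 10, 17 and 18. The C2–C1′ and C3–CH(OMe)2 bonds are cut, the two bonds at the two carbons of the enol ether. This divides the molecule into two aromatic halves of similar size plus a one-carbon unit, with each prenyl group and each oxygen already in place. The forward step needs clean lithiation of 10 at C2, a stable boronate, attack of the electrophile at C3 only, and migration of the aryl group. Two refinements make it safer: the carbenium ion is made beforehand as its tetrafluoroborate so that no free BF3 meets the boronate or the acetal groups, and the boronate is added to it cold.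

10 from 9 from 7. The O6–CH2OMe bond and the C7–CH2 bond are cut, the latter by a retro-Claisen shift to the tertiary allyl ether on O6. The [3,3] shift delivers a linear prenyl group ortho to oxygen without an organometallic reagent on ring A. It requires C7 to be preferred over C5, which the higher C6–C7 bond order of a benzofuran should provide.

7 from 6 from 4 from 1 and 2. The alkene is traced to an alkyne, the furan C2=C3 bond to the ketone of 4 by reduction and dehydration, and the O6–C(tertiary) bond is cut. A tertiary ether cannot be made by SN2, so it is made by propargylic substitution and partial hydrogenation. Placing it on O6 before the ketone is reduced lets it act as the phenol protecting group for that reduction. The dehydration must use acid weak enough for a tertiary propargyl ether, and the hydrogenation must stop at the alkene.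

17 from 15 from 12 from 11 and 13. The C1′–B and C5′–CH2 bonds are each traced to a C–Br bond, and the two MOM ethers are cut. The two bromine atoms of symmetric 11 mark exactly C1′ and C5′, so ring B regiochemistry is bought, not made. The forward steps need mono-exchange of one bromine and attack of the aryl metal at the primary carbon of 13.

## Other disconnections considered

Alternative 1: The cut is the furan O1–C2 bond together with the CHO/2′-OH pair, which are folded back into the pyranone ring of isoflavone A1 (3-[2,4-bis(TBS-oxy)-3-prenylphenyl]-7-(TBS-oxy)-6-prenylchromen-4-one). Its carbonyl carbon is C2 of 25, its O–CH= carbon is the formyl carbon, and its ring oxygen is O2′.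
- **Forward step:** triflation of the chromone carbonyl gives a triflyloxy-benzopyrylium ion. The ortho silyloxy oxygen of the 3-aryl group displaces triflate at that carbon and closes the furan. Mild aqueous base then adds water at the CH of the fused pyrylium, which opens to phenol aldehyde A2.
- **In favour:** the formyl carbon is fixed by connectivity, so the 3-aroyl isomer cannot arise; on this point the alternative is better than the chosen plan, whose endgame depends on the order of operations. Silyl ethers leave with fluoride, so the last step needs no acid; this is also better for the prenyl/phenol pairs.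
- **Against:** the attacking oxygen is hindered (silyl group, flanking prenyl group, chromone). A strong triflating agent and the silyl triflate it releases are cationic initiators in the presence of two prenyl alkenes. Water must add at the CH and not at the O,O-substituted carbon, which would return a chromone. The ring switch is itself without close precedent, so it is no safer as a method than the chosen key step.
- **Comparison:** structurally it forms one C–O bond where the chosen step forms two C–C bonds, and A1 still has to be assembled from two separately prenylated, silyl-protected halves. The step count should be similar or slightly higher (about 12 to 14).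

Alternative 2: The cut is through ring A itself (C4–C5 and C7–C7a), back to acrylate A3 (methyl 2-{[2-(2,4-bis(MOM-oxy)-5-prenylphenyl)-1,3-dithian-2-yl]methyl}acrylate) and ketone A4 (6-methylhept-5-en-2-one).
- **Forward step:** the kinetic methyl enolate of A4 adds to the acrylate methylene, proton transfer gives the internal enolate, and this closes on the ester (Michael addition, then Claisen condensation) to give dione A5.
- **In favour:** the C7 prenyl group is the ketone's own chain, so ring A has no regiochemical question; on this point it is better than the Claisen step of the chosen plan. The enolate chemistry is classical, so on precedent the key step is also better.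
- **Against:** ring A arrives as a cyclohexane-1,3-dione. It still needs dithiane removal, furan closure onto the C7a carbonyl, dehydrogenation to the phenol in the presence of two prenyl groups, and a separate C3 formylation. The one-carbon unit is therefore not part of the key step, and oxidants are needed that the alkenes may not tolerate.
- **Comparison:** it builds by a linear sequence what the chosen plan buys as an aromatic ring; the total would probably exceed 15 steps.

Alternative 3: The cut is at both aryl–CH2 bonds (C7–CH2 and C5′–CH2), back to bis(1,1-dimethylallyl) ether A6 (2-[2-acetoxy-4-(1,1-dimethylallyloxy)phenyl]-6-(1,1-dimethylallyloxy)benzofuran-3-carbaldehyde).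
- **Forward step:** heating in a high-boiling tertiary aniline moves both allyl groups from oxygen to the ortho carbons by two [3,3] shifts, giving A7.
- **In favour:** the prenyl groups arrive last, so they need not survive organolithium, carbenium or oxidation steps; on this point the alternative is better than the chosen plan. The reaction type is the same well-understood shift as step 4, so it is equal on mechanism.
- **Against:** there are two independent regiochemical choices (C7 against C5, C5′ against C3′), so mixtures are likely. An aldehyde and an aryl acetate are exposed to a hot amine. The disconnection also does nothing for the central problem, the C2-aryl/C3-formyl furan, which would need its own key step.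
- **Comparison:** the chosen plan has one regiochemical choice instead of two, because the ring B prenyl group is placed by the position of a bromine. Step counts should be about equal (11 to 13), with lower expected throughput for the alternative.

Key step: step 9

Remark on the chemistry (assumptions): "prenyl" means 3-methylbut-2-enyl. The Claisen shift of 7 is assumed to favour C7 over C5. 23 is drawn ring-closed although it can equilibrate with the ring-opened hydroxy ketone. The configuration of 22 (aryl trans to the acetal carbon, boron cis to it) is the one that anti addition across C2=C3 requires.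

## Route

Step 1
Reactants: 1 6-hydroxybenzofuran-3(2H)-one; 2 2-methylbut-3-yn-2-ol
Product: 4 6-[(2-methylbut-3-yn-2-yl)oxy]benzofuran-3(2H)-one, via trifluoroacetate 3 (not isolated)
Conditions: 2, (CF3CO)2O, DBU, MeCN, −5 °C; then 1, DBU, CuCl2·2H2O (cat.), MeCN, 0 °C
Reagents that add atoms: none
Why: Copper-catalysed propargylic etherification: the copper acetylide of 3 ionises to a stabilised tertiary propargyl cation equivalent that the phenoxide of 1 captures at oxygen, giving a tertiary ether that SN2 cannot make; the phenol (a vinylogous acid) is the only site deprotonated by one equivalent of DBU at 0 °C, and the new ether also masks the phenol for step 2.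

Step 2
Reactants: 4 6-[(2-methylbut-3-yn-2-yl)oxy]benzofuran-3(2H)-one
Product: 6 6-[(2-methylbut-3-yn-2-yl)oxy]benzofuran, via benzylic alcohol 5 (not isolated)
Conditions: NaBH4, MeOH/THF, 0 °C; then 1 M aq. HCl, rt
Reagents that add atoms: none
Why: Borohydride reduction of the aryl ketone (no longer deactivated by a para-phenoxide) followed by acid-catalysed dehydration; the benzylic cation is stabilised by the para ether oxygen and the ortho ring oxygen and loses a proton to give the aromatic furan, while the alkyne is inert to NaBH4 and the tertiary propargyl ether should survive brief dilute acid.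

Step 3
Reactants: 6 6-[(2-methylbut-3-yn-2-yl)oxy]benzofuran
Product: 7 6-[(2-methylbut-3-en-2-yl)oxy]benzofuran
Conditions: H2 (1 atm), Pd/CaCO3 poisoned with Pb(OAc)2 (Lindlar catalyst), quinoline, EtOAc, rt
Reagents that add atoms: none
Why: Lindlar semihydrogenation: the poisoned catalyst reduces the terminal alkyne and stops at the alkene, leaving the furan C2=C3 bond and the aryl ether untouched.

Step 4
Reactants: 7 6-[(2-methylbut-3-en-2-yl)oxy]benzofuran
Product: 9 7-prenylbenzofuran-6-ol, via dienone 8 (not isolated)
Conditions: PhNEt2, 140 °C
Reagents that add atoms: none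
Why: Aromatic Claisen rearrangement: a chair [3,3] shift joins the allyl terminus to C7 and gives dienone 8, which tautomerises to the phenol; C7 should be preferred over C5 because the C6–C7 bond of a benzofuran has the higher double-bond character, the gem-dimethyl group lowers the temperature needed, and the amine solvent buffers acid that could cyclise the ortho-prenylphenol.

Step 5
Reactants: 9 7-prenylbenzofuran-6-ol
Product: 10 6-(methoxymethoxy)-7-prenylbenzofuran
Conditions: MOMCl, i-Pr2NEt, CH2Cl2, 0 °C to rt
Reagents that add atoms: chloromethyl methyl ether (MOMCl), COCCl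
Why: O-alkylation of the phenol to its MOM ether; the group is stable to n-BuLi at −78 °C and does not draw lithiation away from the more acidic C2–H.

Step 6
Reactants: 11 4,6-dibromoresorcinol
Product: 12 1,5-dibromo-2,4-bis(methoxymethoxy)benzene
Conditions: MOMCl, i-Pr2NEt, CH2Cl2, 0 °C to rt
Reagents that add atoms: chloromethyl methyl ether (MOMCl), COCCl
Why: Double MOM ether formation; both phenols are acidified by the ortho bromines and alkylate readily.

Step 7
Reactants: 12 1,5-dibromo-2,4-bis(methoxymethoxy)benzene; 13 1-bromo-3-methylbut-2-ene
Product: 15 1-bromo-2,4-bis(methoxymethoxy)-5-prenylbenzene, via aryllithium 14 (not isolated)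
Conditions: n-BuLi (1.0 equiv), THF, −78 °C; CuBr·SMe2 (10 mol%); 13, −78 °C to rt
Reagents that add atoms: none
Why: Bromine–lithium exchange followed by copper-catalysed allylic substitution: one equivalent of n-BuLi exchanges one of the two equivalent bromines (a second exchange to a dianion is much slower), the MOM oxygen chelates the lithium, and the aryl copper species attacks prenyl bromide at its primary carbon to give the linear prenyl arene.

Step 8
Reactants: 15 1-bromo-2,4-bis(methoxymethoxy)-5-prenylbenzene
Product: 17 2-[2,4-bis(methoxymethoxy)-5-prenylphenyl]-4,4,5,5-tetramethyl-1,3,2-dioxaborolane, via aryllithium 16 (not isolated)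
Conditions: n-BuLi, THF, −78 °C; i-PrOBpin, −78 °C to rt
Reagents that add atoms: 2-isopropoxy-4,4,5,5-tetramethyl-1,3,2-dioxaborolane, CC(C)OB1OC(C)(C)C(C)(C)O1
Why: Bromine–lithium exchange and borylation: exchange is faster than deprotonation of the benzylic/allylic CH2 at −78 °C, and the aryllithium adds to boron and expels isopropoxide to give the pinacol ester.

Step 9
Reactants: 10 6-(methoxymethoxy)-7-prenylbenzofuran; 17 2-[2,4-bis(methoxymethoxy)-5-prenylphenyl]-4,4,5,5-tetramethyl-1,3,2-dioxaborolane; 18 trimethyl orthoformate
Product: 22 trans-2-[2,4-bis(methoxymethoxy)-5-prenylphenyl]-3-(dimethoxymethyl)-6-(methoxymethoxy)-7-prenyl-2-(pinacolboryl)-2,3-dihydrobenzofuran (racemic; aryl trans to the acetal carbon), via 2-lithiobenzofuran 19 (not isolated), via lithium boronate complex 20 (not isolated), via dimethoxycarbenium tetrafluoroborate 21 (not isolated)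
Conditions: 10, n-BuLi, THF, −78 °C; 17, −78 to 0 °C; then added at −78 °C to [HC(OMe)2]BF4 (from 18 and BF3·OEt2, CH2Cl2, −30 °C); Et3N, −78 °C
Reagents that add atoms: none
Why: Proposed new method: n-BuLi removes the most acidic proton of 10 (C2–H of the furan), and 19 adds to the boron of 17 to give tetracoordinate boronate 20, whose C2=C3 enol ether is made far more electron-rich by the adjacent anionic C–B bond. C3 then attacks dimethoxycarbenium ion 21 while the ring B aryl group shifts from boron to C2 in an electrophile-induced 1,2-metalate rearrangement, which forms C3–CH(OMe)2 and C2–C1′ and leaves a neutral pinacol boronate on C2. The closest known reaction type is the electrophile-triggered 1,2-migration of indol-2-yl and benzofuran-2-yl boronate complexes with allyl, alkyl, halogen and iminium electrophiles (the addition half of a Zweifel-type coupling); a dialkoxycarbenium electrophile and an ortho-alkoxyaryl migrating group are untested. No ring is closed. The two new stereocentres C2 and C3 are set together by the anti-periplanar demand of the shift: the aryl group enters C2 on the face opposite to the electrophile arriving at C3, so aryl and acetal are trans and boron is cis to the acetal; with no chiral element present 22 is racemic, and both centres are erased in steps 10 and 11. The step needs attack at C3 and not at the prenyl alkenes, the ipso carbon of ring B or the MOM oxygens; the boronate-activated enol ether is by far the strongest nucleophile present, and aryl is the only carbon ligand able to migrate because the other one is the acceptor and pinacol oxygens migrate very poorly. Pre-forming 21 as a BF4 salt free of BF3, adding 20 to it at −78 °C and quenching cold with amine keeps Lewis acid away from the MOM ethers, the new acetal and the alkenes.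

Step 10
Reactants: 22 trans-2-aryl-3-(dimethoxymethyl)-2-(pinacolboryl)-2,3-dihydrobenzofuran (as in step 9)
Product: 23 2-[2,4-bis(methoxymethoxy)-5-prenylphenyl]-3-(dimethoxymethyl)-6-(methoxymethoxy)-7-prenyl-2,3-dihydrobenzofuran-2-ol (racemic; mixture of C2 epimers)
Conditions: NaBO3·4H2O, THF/H2O (1:1), 0 °C to rt; aq. NH4Cl
Reagents that add atoms: sodium perborate tetrahydrate, O.O.O.O.[Na+].[O-]OB=O
Why: Oxidation of the C–B bond: peroxoborate adds to boron, C2 shifts from boron to oxygen with retention and the borate ester hydrolyses to the hemiketal; the oxidant is nucleophilic and should leave the electron-rich prenyl alkenes alone, and the labile hemiketal centre is of no consequence.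

Step 11
Reactants: 23 2-aryl-3-(dimethoxymethyl)-2,3-dihydrobenzofuran-2-ol (as in step 10)
Product: 24 2-[2,4-bis(methoxymethoxy)-5-prenylphenyl]-3-(dimethoxymethyl)-6-(methoxymethoxy)-7-prenylbenzofuran
Conditions: PPTS (cat.), 4 Å MS, CH2Cl2, rt
Reagents that add atoms: none
Why: Acid-catalysed dehydration of a hemiketal: ionisation gives a C2 oxocarbenium ion stabilised by O1 and by the ortho and para alkoxy groups of ring B, and loss of the C3 proton aromatises the furan; anhydrous PPTS is too weak to open the dimethyl acetal or the MOM ethers at a comparable rate, so O1–C2 stays closed while the formyl carbon is still masked, and both stereocentres disappear.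

Step 12
Reactants: 24 2-[2,4-bis(methoxymethoxy)-5-prenylphenyl]-3-(dimethoxymethyl)-6-(methoxymethoxy)-7-prenylbenzofuran
Product: 25 Eryvarin Q, 2-(2,4-dihydroxy-5-prenylphenyl)-6-hydroxy-7-prenylbenzofuran-3-carbaldehyde
Conditions: 3 M aq. HCl, MeOH/THF, 40 °C
Reagents that add atoms: water, O
Why: Acid-catalysed acetal cleavage: the three MOM groups are transferred to methanol as dimethoxymethane and the dimethyl acetal hydrolyses to the conjugated aldehyde; the water present should drive any cyclic mixed acetal with O2′ on to the open hydroxy aldehyde, and dilute acid at 40 °C should stay below the threshold for prenyl-to-phenol cyclisation.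

## Compound list

1 | 6-hydroxybenzofuran-3(2H)-one | O=C1COc2cc(O)ccc12 | starting material
2 | 2-methylbut-3-yn-2-ol | CC(C)(O)C#C | starting material
3 | 2-methylbut-3-yn-2-yl trifluoroacetate | CC(C)(OC(=O)C(F)(F)F)C#C | intermediate
4 | 6-[(2-methylbut-3-yn-2-yl)oxy]benzofuran-3(2H)-one | O=C1COc2cc(OC(C)(C)C#C)ccc12 | intermediate
5 | 6-[(2-methylbut-3-yn-2-yl)oxy]-2,3-dihydrobenzofuran-3-ol (racemic) | OC1COc2cc(OC(C)(C)C#C)ccc12 | intermediate
6 | 6-[(2-methylbut-3-yn-2-yl)oxy]benzofuran | C#CC(C)(C)Oc1ccc2ccoc2c1 | intermediate
7 | 6-[(2-methylbut-3-en-2-yl)oxy]benzofuran | C=CC(C)(C)Oc1ccc2ccoc2c1 | intermediate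
8 | 7-(3-methylbut-2-enyl)-7H-benzofuran-6-one (racemic) | O=C1C=Cc2ccoc2C1CC=C(C)C | intermediate
9 | 7-(3-methylbut-2-enyl)benzofuran-6-ol | CC(C)=CCc1c(O)ccc2ccoc12 | intermediate
10 | 6-(methoxymethoxy)-7-(3-methylbut-2-enyl)benzofuran | COCOc1ccc2ccoc2c1CC=C(C)C | intermediate
11 | 4,6-dibromoresorcinol | Oc1cc(O)c(Br)cc1Br | starting material
12 | 1,5-dibromo-2,4-bis(methoxymethoxy)benzene | COCOc1cc(OCOC)c(Br)cc1Br | intermediate
13 | 1-bromo-3-methylbut-2-ene | CC(C)=CCBr | starting material
14 | [5-bromo-2,4-bis(methoxymethoxy)phenyl]lithium | [Li]c1cc(Br)c(OCOC)cc1OCOC | intermediate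
15 | 1-bromo-2,4-bis(methoxymethoxy)-5-(3-methylbut-2-enyl)benzene | COCOc1cc(OCOC)c(CC=C(C)C)cc1Br | intermediate
16 | [2,4-bis(methoxymethoxy)-5-(3-methylbut-2-enyl)phenyl]lithium | [Li]c1cc(CC=C(C)C)c(OCOC)cc1OCOC | intermediate
17 | 2-[2,4-bis(methoxymethoxy)-5-(3-methylbut-2-enyl)phenyl]-4,4,5,5-tetramethyl-1,3,2-dioxaborolane | CC1(C)OB(OC1(C)C)c1cc(CC=C(C)C)c(OCOC)cc1OCOC | intermediate
18 | trimethyl orthoformate | COC(OC)OC | starting material
19 | [6-(methoxymethoxy)-7-(3-methylbut-2-enyl)benzofuran-2-yl]lithium | [Li]c1cc2ccc(OCOC)c(CC=C(C)C)c2o1 | intermediate
20 | lithium [2,4-bis(methoxymethoxy)-5-(3-methylbut-2-enyl)phenyl][6-(methoxymethoxy)-7-(3-methylbut-2-enyl)benzofuran-2-yl](pinacolato)borate | [Li+].COCOc1ccc2cc(oc2c1CC=C(C)C)[B-]1(OC(C)(C)C(C)(C)O1)c1cc(CC=C(C)C)c(OCOC)cc1OCOC | intermediate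
21 | dimethoxycarbenium tetrafluoroborate | CO[CH+]OC.F[B-](F)(F)F | intermediate
22 | trans-2-[2,4-bis(methoxymethoxy)-5-(3-methylbut-2-enyl)phenyl]-3-(dimethoxymethyl)-6-(methoxymethoxy)-7-(3-methylbut-2-enyl)-2-(4,4,5,5-tetramethyl-1,3,2-dioxaborolan-2-yl)-2,3-dihydrobenzofuran (racemic; one enantiomer drawn) | COC(OC)[C@@H]1c2ccc(OCOC)c(CC=C(C)C)c2O[C@@]1(B1OC(C)(C)C(C)(C)O1)c1cc(CC=C(C)C)c(OCOC)cc1OCOC | intermediate
23 | 2-[2,4-bis(methoxymethoxy)-5-(3-methylbut-2-enyl)phenyl]-3-(dimethoxymethyl)-6-(methoxymethoxy)-7-(3-methylbut-2-enyl)-2,3-dihydrobenzofuran-2-ol (racemic; C2 epimers) | COC(OC)C1c2ccc(OCOC)c(CC=C(C)C)c2OC1(O)c1cc(CC=C(C)C)c(OCOC)cc1OCOC | intermediate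
24 | 2-[2,4-bis(methoxymethoxy)-5-(3-methylbut-2-enyl)phenyl]-3-(dimethoxymethyl)-6-(methoxymethoxy)-7-(3-methylbut-2-enyl)benzofuran | COC(OC)c1c(-c2cc(CC=C(C)C)c(OCOC)cc2OCOC)oc2c(CC=C(C)C)c(OCOC)ccc12 | intermediate
25 | Eryvarin Q, 2-[2,4-dihydroxy-5-(3-methylbut-2-enyl)phenyl]-6-hydroxy-7-(3-methylbut-2-enyl)benzofuran-3-carbaldehyde | CC(C)=CCc1cc(-c2oc3c(CC=C(C)C)c(O)ccc3c2C=O)c(O)cc1O | target

## Step count and least certain steps

Total: 12 steps. Longest linear sequence: 9 steps (steps 1 to 5, then 9 to 12); the ring B arm is steps 6 to 8.

**Step 9 (key step, proposed new method).**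
- **What may go wrong:** attack of the carbenium ion at the ipso carbon of the electron-rich migrating ring or at C2 (loss of boron) instead of C3; slow migration of the hindered ortho-alkoxyaryl group, which would let the C3-alkylated intermediate fragment; ionisation of MOM groups and cationic attack on the prenyl alkenes if Lewis acid or temperature is not controlled.
- **Fallback (known chemistry):** it sets out from 10 and 15 and rejoins the route at 25.
  - 10 is lithiated as in step 9 and transmetalated with ZnCl2 to [6-(methoxymethoxy)-7-prenylbenzofuran-2-yl]zinc chloride F1.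
  - Negishi coupling of this reagent with 15 (Pd(PPh3)4, a zerovalent palladium catalyst, THF, 50 °C) should give 2-[2,4-bis(methoxymethoxy)-5-prenylphenyl]-6-(methoxymethoxy)-7-prenylbenzofuran F2.
  - Vilsmeier–Haack formylation (POCl3, DMF, 0 °C to rt, then aqueous NaOAc) at C3, the most nucleophilic position of a 2-arylbenzofuran, should give 2-[2,4-bis(methoxymethoxy)-5-prenylphenyl]-6-(methoxymethoxy)-7-prenylbenzofuran-3-carbaldehyde F3.
  - The conditions of step 12 then remove the MOM groups to give 25.
- **Cost of the fallback:** it is one step shorter than steps 9 to 12, but the chloroiminium reagent meets MOM ethers and two prenyl groups, and ring A C5 and ring B compete as formylation sites.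

**Step 11 (with step 10).**
- **What may go wrong:** ring opening of the hemiketal to the hydroxy ketone, under the mildly basic oxidation or the acidic dehydration, followed by loss of methanol or capture of the acetal carbon by the freed ring A phenol. This would lead to the 3-aroyl regioisomer.
- **Fallback:** it sets out from 22 and rejoins at 24 without opening O1–C2.
  - Protodeboronation of the tertiary benzylic boronic ester (TBAF·3H2O, toluene, 50 °C) should give trans-2-[2,4-bis(methoxymethoxy)-5-prenylphenyl]-3-(dimethoxymethyl)-6-(methoxymethoxy)-7-prenyl-2,3-dihydrobenzofuran F4.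
  - Dehydrogenation with DDQ (1,4-dioxane, rt to 60 °C) through hydride loss from the doubly activated C2–H should give 24.
- **Cost of the fallback:** the benzylic/allylic CH2 groups of the prenyl chains are competing sites for the quinone.

**Step 12.**
- **What may go wrong:** acid-promoted cyclisation of a prenyl group onto its neighbouring free phenol (chroman formation), and retention of the formyl carbon as a cyclic mixed acetal with O2′.
- **Fallback:** it sets out from 24 and rejoins at 25 in one aprotic operation. Me2BBr (CH2Cl2, −78 °C) cleaves the MOM ethers and the dimethyl acetal through boron-bound phenoxides and α-bromo ethers, and a cold NaHCO3 quench releases the phenols and the aldehyde. No Brønsted acid meets a free ortho-prenylphenol. No new isolated compound arises.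

**Step 4.**
- **What may go wrong:** partial migration to C5 instead of C7, and thermal cyclisation of the ortho-prenylphenol.
- **Fallback:** it sets out from 1 and rejoins at 10, placing the prenyl group by directed metalation instead of a sigmatropic shift.
  - MOM protection of 1 (MOMCl, i-Pr2NEt) gives 6-(methoxymethoxy)benzofuran-3(2H)-one F5.
  - NaBH4 reduction and dehydration (MsCl, Et3N) give 6-(methoxymethoxy)benzofuran F6.
  - C2 is blocked with n-BuLi and Me3SiCl to give trimethyl[6-(methoxymethoxy)benzofuran-2-yl]silane F7.
  - s-BuLi/TMEDA (THF, −78 °C) metalates C7, the position between O1 and the MOM oxygen; CuBr·SMe2 (cat.) and 13 give trimethyl[6-(methoxymethoxy)-7-prenylbenzofuran-2-yl]silane F8.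
  - TBAF removes the silyl group to give 10.
- **Cost of the fallback:** five steps, the same number as steps 1 to 5.

## Further compounds

F1 | step 9 | [6-(methoxymethoxy)-7-(3-methylbut-2-enyl)benzofuran-2-yl]zinc chloride | Cl[Zn]c1cc2ccc(OCOC)c(CC=C(C)C)c2o1
F2 | step 9 | 2-[2,4-bis(methoxymethoxy)-5-(3-methylbut-2-enyl)phenyl]-6-(methoxymethoxy)-7-(3-methylbut-2-enyl)benzofuran | COCOc1cc(OCOC)c(CC=C(C)C)cc1-c1cc2ccc(OCOC)c(CC=C(C)C)c2o1
F3 | step 9 | 2-[2,4-bis(methoxymethoxy)-5-(3-methylbut-2-enyl)phenyl]-6-(methoxymethoxy)-7-(3-methylbut-2-enyl)benzofuran-3-carbaldehyde | COCOc1cc(OCOC)c(CC=C(C)C)cc1-c1oc2c(CC=C(C)C)c(OCOC)ccc2c1C=O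
F4 | step 11 | trans-2-[2,4-bis(methoxymethoxy)-5-(3-methylbut-2-enyl)phenyl]-3-(dimethoxymethyl)-6-(methoxymethoxy)-7-(3-methylbut-2-enyl)-2,3-dihydrobenzofuran (racemic; one enantiomer drawn) | COC(OC)[C@@H]1c2ccc(OCOC)c(CC=C(C)C)c2O[C@H]1c1cc(CC=C(C)C)c(OCOC)cc1OCOC
F0 | step 12 | none | none
F5 | step 4 | 6-(methoxymethoxy)benzofuran-3(2H)-one | COCOc1ccc2C(=O)COc2c1
F6 | step 4 | 6-(methoxymethoxy)benzofuran | COCOc1ccc2ccoc2c1
F7 | step 4 | trimethyl[6-(methoxymethoxy)benzofuran-2-yl]silane | COCOc1ccc2cc([Si](C)(C)C)oc2c1
F8 | step 4 | trimethyl[6-(methoxymethoxy)-7-(3-methylbut-2-enyl)benzofuran-2-yl]silane | COCOc1ccc2cc([Si](C)(C)C)oc2c1CC=C(C)C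
A1 | alternative 1 | 3-[2,4-bis(tert-butyldimethylsilyloxy)-3-(3-methylbut-2-enyl)phenyl]-7-(tert-butyldimethylsilyloxy)-6-(3-methylbut-2-enyl)chromen-4-one | O=c1c(-c2ccc(O[Si](C)(C)C(C)(C)C)c(CC=C(C)C)c2O[Si](C)(C)C(C)(C)C)coc2cc(O[Si](C)(C)C(C)(C)C)c(CC=C(C)C)cc12
A2 | alternative 1 | 6-(tert-butyldimethylsilyloxy)-2-[4-(tert-butyldimethylsilyloxy)-2-hydroxy-5-(3-methylbut-2-enyl)phenyl]-7-(3-methylbut-2-enyl)benzofuran-3-carbaldehyde | O=Cc1c(-c2cc(CC=C(C)C)c(O[Si](C)(C)C(C)(C)C)cc2O)oc2c(CC=C(C)C)c(O[Si](C)(C)C(C)(C)C)ccc12
A3 | alternative 2 | methyl 2-{[2-(2,4-bis(methoxymethoxy)-5-(3-methylbut-2-enyl)phenyl)-1,3-dithian-2-yl]methyl}prop-2-enoate | C=C(CC1(SCCCS1)c1cc(CC=C(C)C)c(OCOC)cc1OCOC)C(=O)OC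
A4 | alternative 2 | 6-methylhept-5-en-2-one | CC(=O)CCC=C(C)C
A5 | alternative 2 | 4-{[2-(2,4-bis(methoxymethoxy)-5-(3-methylbut-2-enyl)phenyl)-1,3-dithian-2-yl]methyl}-2-(3-methylbut-2-enyl)cyclohexane-1,3-dione (mixture of diastereomers) | O=C1CCC(CC2(SCCCS2)c2cc(CC=C(C)C)c(OCOC)cc2OCOC)C(=O)C1CC=C(C)C
A6 | alternative 3 | 2-[2-acetoxy-4-(2-methylbut-3-en-2-yloxy)phenyl]-6-(2-methylbut-3-en-2-yloxy)benzofuran-3-carbaldehyde | CC(=O)Oc1cc(OC(C)(C)C=C)ccc1-c1oc2cc(OC(C)(C)C=C)ccc2c1C=O
A7 | alternative 3 | 2-[2-acetoxy-4-hydroxy-5-(3-methylbut-2-enyl)phenyl]-6-hydroxy-7-(3-methylbut-2-enyl)benzofuran-3-carbaldehyde | CC(=O)Oc1cc(O)c(CC=C(C)C)cc1-c1oc2c(CC=C(C)C)c(O)ccc2c1C=O
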